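**Assumption:** the target, tetracosyl 2,3-dihydroxybenzoate (C31H54O4), has no stereocentre, so it is achiral and no enantiocontrol is needed; the route is a paper design and has not been run.

**Retrosynthetic overview**
1. Target ⇒ tetracosyl 2,3-bis(benzyloxy)benzoate (hydrogenolysis last) ⇒ ester C–O bond ⇒ 2,3-bis(benzyloxy)benzoic acid + tetracosan-1-ol.
2. Tetracosan-1-ol ⇒ tert-butyl tetracosanoate ⇒ tert-butyl 3-oxotetracosanoate (3-oxo group removed by reduction, mesylation, elimination, hydrogenation).
3. Key C–C bond (C2–C3 of the C24 chain): crossed Claisen condensation of the lithium enolate of tert-butyl acetate with methyl docosanoate (C2 + C22).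
4. Acid fragment from 2,3-dihydroxybenzoic acid by perbenzylation and saponification.
5. No ring is formed; the only ring (benzene) is bought in 2,3-dihydroxybenzoic acid.

**Route**

Step 1
Reactants: 1 tert-butyl acetate; 2 methyl docosanoate
Product: 4 tert-butyl 3-oxotetracosanoate, via tert-butyl acetate lithium enolate 3 (not isolated)
Conditions: LDA (3.0 equiv, commercial solution), THF, −78 °C, then 1 (3.0 equiv), 45 min; 2 in THF, −40 °C → rt; 1 M HCl quench at 0 °C
Reagents that add atoms: none
Why: Crossed Claisen condensation: the preformed, bulky ester enolate self-condenses only slowly, acylates on the methyl ester, and deprotonation of the β-keto ester product by excess enolate drives the reaction; no stereocentre is formed.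

Step 2
Reactants: 4 tert-butyl 3-oxotetracosanoate
Product: 5 tert-butyl 3-hydroxytetracosanoate (racemic)
Conditions: NaBH4 (1.5 equiv), THF/MeOH 4:1, 0 °C → rt
Reagents that add atoms: none
Why: Chemoselective borohydride reduction of the ketone beside the tert-butyl ester; the C3 carbinol centre is formed racemic on purpose because it is removed in step 4.

Step 3
Reactants: 5 tert-butyl 3-hydroxytetracosanoate
Product: 6 tert-butyl 3-(methylsulfonyloxy)tetracosanoate (racemic)
Conditions: MsCl (1.3 equiv), Et3N (1.6 equiv), CH2Cl2, 0 °C
Reagents that add atoms: methanesulfonyl chloride, CS(=O)(=O)Cl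
Why: Standard O-sulfonylation of an unhindered secondary alcohol turns the hydroxyl into a leaving group; the ester is untouched.

Step 4
Reactants: 6 tert-butyl 3-(methylsulfonyloxy)tetracosanoate
Product: 7 tert-butyl (E)-tetracos-2-enoate
Conditions: DBU (2.0 equiv), CH2Cl2, 0 °C → rt
Reagents that add atoms: none
Why: E1cB β-elimination of a β-mesyloxy ester gives the conjugated E-enoate; any Z or β,γ isomer converges in step 5.

Step 5
Reactants: 7 tert-butyl (E)-tetracos-2-enoate
Product: 8 tert-butyl tetracosanoate
Conditions: H2 (1 atm), 10% Pd/C, EtOAc/THF, rt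
Reagents that add atoms: none
Why: Catalytic hydrogenation of an unhindered disubstituted alkene; the tert-butyl ester is inert.

Step 6
Reactants: 8 tert-butyl tetracosanoate
Product: 9 tetracosan-1-ol
Conditions: LiAlH4 (1.5 equiv), THF, 0 °C → reflux; Fieser work-up (H2O, 15% NaOH, H2O); recrystallise from acetone
Reagents that add atoms: none
Why: Hydride reduction of the ester to the primary alcohol; there is no other reducible group.

Step 7
Reactants: 10 2,3-dihydroxybenzoic acid
Product: 11 benzyl 2,3-bis(benzyloxy)benzoate
Conditions: BnBr (3.5 equiv), K2CO3 (4.0 equiv), DMF, 60 °C, 16 h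
Reagents that add atoms: benzyl bromide, BrCc1ccccc1
Why: Williamson ether synthesis and carboxylate alkylation (SN2) on all three acidic OH groups; excess reagent and heat overcome the hydrogen-bonded 2-OH.

Step 8
Reactants: 11 benzyl 2,3-bis(benzyloxy)benzoate
Product: 12 2,3-bis(benzyloxy)benzoic acid
Conditions: 5 M aq NaOH (5 equiv), MeOH/THF, 65 °C; then 1 M HCl to pH 2
Reagents that add atoms: sodium hydroxide, [Na+].[OH-] (supplies the carboxyl OH oxygen)
Why: Saponification cleaves only the benzyl ester; the aryl benzyl ethers are stable to base.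

Step 9
Reactants: 12 2,3-bis(benzyloxy)benzoic acid (1.2 equiv); 9 tetracosan-1-ol
Product: 13 tetracosyl 2,3-bis(benzyloxy)benzoate
Conditions: EDC·HCl (1.5 equiv), DMAP (0.5 equiv), CH2Cl2/THF 3:1, 35 °C, 24 h
Reagents that add atoms: none
Why: Steglich esterification: carbodiimide activation with DMAP acyl transfer couples the primary alcohol under neutral conditions that leave the benzyl ethers intact; mild warming keeps the waxy alcohol in solution.

Step 10
Reactants: 13 tetracosyl 2,3-bis(benzyloxy)benzoate
Product: 14 tetracosyl 2,3-dihydroxybenzoate (Gentiside K)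
Conditions: H2 (1 atm), 10% Pd/C, THF/EtOAc 1:1, rt; filter through Celite under N2
Reagents that add atoms: none
Why: Hydrogenolysis removes both O-benzyl groups; the ester is a plain alkyl benzoate (no benzylic C–O), so it survives and the catechol is released under neutral conditions.

**Compound list**
1 | tert-butyl acetate | CC(=O)OC(C)(C)C | starting material
2 | methyl docosanoate (methyl behenate) | CCCCCCCCCCCCCCCCCCCCCC(=O)OC | starting material
3 | tert-butyl acetate lithium enolate | [Li+].[O-]C(=C)OC(C)(C)C | intermediate
4 | tert-butyl 3-oxotetracosanoate | CCCCCCCCCCCCCCCCCCCCCC(=O)CC(=O)OC(C)(C)C | intermediate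
5 | tert-butyl 3-hydroxytetracosanoate (racemic) | CCCCCCCCCCCCCCCCCCCCCC(O)CC(=O)OC(C)(C)C | intermediate
6 | tert-butyl 3-(methylsulfonyloxy)tetracosanoate (racemic) | CCCCCCCCCCCCCCCCCCCCCC(OS(C)(=O)=O)CC(=O)OC(C)(C)C | intermediate
7 | tert-butyl (E)-tetracos-2-enoate | CCCCCCCCCCCCCCCCCCCCC/C=C/C(=O)OC(C)(C)C | intermediate
8 | tert-butyl tetracosanoate | CCCCCCCCCCCCCCCCCCCCCCCC(=O)OC(C)(C)C | intermediate
9 | tetracosan-1-ol | CCCCCCCCCCCCCCCCCCCCCCCCO | intermediate
10 | 2,3-dihydroxybenzoic acid | OC(=O)c1cccc(O)c1O | starting material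
11 | benzyl 2,3-bis(benzyloxy)benzoate | O=C(OCc1ccccc1)c1cccc(OCc2ccccc2)c1OCc1ccccc1 | intermediate
12 | 2,3-bis(benzyloxy)benzoic acid | OC(=O)c1cccc(OCc2ccccc2)c1OCc1ccccc1 | intermediate
13 | tetracosyl 2,3-bis(benzyloxy)benzoate | CCCCCCCCCCCCCCCCCCCCCCCCOC(=O)c1cccc(OCc2ccccc2)c1OCc1ccccc1 | intermediate
14 | tetracosyl 2,3-dihydroxybenzoate (Gentiside K) | CCCCCCCCCCCCCCCCCCCCCCCCOC(=O)c1cccc(O)c1O | target

**Totals**
Total step count: 10. Longest linear sequence: 8 (steps 1–6, 9, 10); steps 7–8 form the convergent acid branch.

**Three steps most likely to fail, with fallbacks**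

Step 1 (crossed Claisen). The waxy ester 2 is poorly soluble in cold THF, so conversion may stall or self-condensation of 1 may compete. The fallback sets out from 2 and comes back at 5. Reduce 2 with LiAlH4 (THF, 0 °C → reflux) to docosan-1-ol F1. Oxidise with Dess–Martin periodinane (CH2Cl2, rt) to docosanal F2. Add F2 in THF to the lithium enolate 3 (LDA, 1, THF, −78 °C → −20 °C). This aldol addition gives racemic 5 directly, so the C2–C3 bond is made by addition to an aldehyde instead of acylation, and step 2 is not needed.

Step 4 (elimination of the β-mesylate). Elimination may be incomplete or give material that is hard to separate from 6. The fallback sets out from 5 and comes back at 8. Treat 5 with 1,1'-thiocarbonyldiimidazole and DMAP (1,2-dichloroethane, 60 °C) to give tert-butyl 3-[(1H-imidazol-1-ylcarbonothioyl)oxy]tetracosanoate F3. Reduce it with Bu3SnH and AIBN (toluene, 110 °C). This Barton–McCombie radical deoxygenation gives 8 directly and bypasses steps 3–5.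

Step 9 (esterification). The ortho-substituted acid 12 can rearrange to the N-acylurea, and 9 is sparingly soluble, so coupling may be slow. The fallback sets out from 9 and comes back at 13, with the roles of the partners inverted. Convert 9 with MsCl and Et3N (CH2Cl2/THF, 0 °C → rt) into tetracosyl methanesulfonate F4. Heat F4 with 12 and Cs2CO3 in DMF at 70 °C. SN2 O-alkylation of the caesium carboxylate gives 13 without any acyl activation.

**Further compounds**
F1 | step 1 | docosan-1-ol | CCCCCCCCCCCCCCCCCCCCCCO
F2 | step 1 | docosanal | CCCCCCCCCCCCCCCCCCCCCC=O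
F3 | step 4 | tert-butyl 3-[(1H-imidazol-1-ylcarbonothioyl)oxy]tetracosanoate (racemic) | CCCCCCCCCCCCCCCCCCCCCC(OC(=S)n1ccnc1)CC(=O)OC(C)(C)C
F4 | step 9 | tetracosyl methanesulfonate | CCCCCCCCCCCCCCCCCCCCCCCCOS(C)(=O)=O
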